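## Structural features

Candidone is a flavanone: a pentasubstituted benzene ring A is fused through C4a and C8a to a dihydropyranone ring C (O1, C2, C3, C4 carbonyl), and C2 carries an unsubstituted phenyl ring B. Ring A has the phloroglucinol pattern with all three oxygens differentiated (O1 on C8a, methyl ethers on C5 and C7), a prenyl group on C8 and its only hydrogen on C6, so the C8 versus C6 placement of the prenyl chain is a regiochemical problem. The single stereocenter is C2 (S, read from the SMILES), a benzylic carbon bound to O1 and beta to the C4 ketone, with no neighbouring stereocenter to relay from. C2 is configurationally fragile: base (E1cB through the C3 enolate) or acid opens the O1–C2 bond to the 2'-hydroxychalcone, and reclosure racemises. The prenyl alkene is sensitive to acid (cyclisation onto an ortho phenol, hydration), to electrophiles and to hydrogenation. The real difficulty is to close ring C with C2 in one configuration without passing through the chalcone equilibrium, on a ring A whose five substituents are correctly placed. The key step exploits two facts: O1 and the C4 acyl carbon sit on adjacent ring carbons C8a and C4a, and the C5 methoxy group is ortho to C4a. An aryne across C4a–C8a is therefore polarised by that methoxy group in the sense needed to accept oxygen at C8a and the acyl carbon at C4a.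

## Logic of the disconnections

**15 to 11 + 12.** The bonds cut are O1–C8a and C4–C4a, the pair that joins ring C to ring A. This removes ring C in one operation and leaves C2 in the acyclic 12, where it cannot racemise by ring opening and which is available as one enantiomer. The other partner is 13, released from 11 by fluoride; it is electrophilic at C8a and, once oxygen has added, nucleophilic at C4a (as 14). The gain is that a bicyclic chiral target becomes one achiral arene and one purchased chiral hydroxy ester. The forward step must add oxygen to C8a and not C4a, acylate 14 faster than it is protonated, and preserve the configuration of the alkoxide of 12 and of 15 under fluoride conditions.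

**11 to 9.** The O–S bond of the triflate is cut, and the oxygen on C8a reverts to the carbamate that directed the assembly of ring A. The same oxygen thus serves as directing group, then as leaving group when 13 forms. The forward step must unmask 10 without acid, because the aryl–silicon bond on this electron-rich ring is prone to protodesilylation and an ortho-prenyl phenol cyclises under acid.

**9 to 6 + 3.** The bond cut is C8–C1' (aryl–CH2 of the prenyl chain). With silicon in place, the carbon between the carbamate oxygen and the C7 methoxy group is the only one still flanked by the carbamate and a methoxy group, so metalation (to 7) and alkylation (to 8) put the chain on the future C8. The carbon between the two methoxy groups has only the weaker directors, keeps its hydrogen and becomes C6. The forward step must couple 3 at its primary carbon and trap 7 before the carbamoyl group migrates.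

**6 to 2.** The bond cut is C4a–Si. Silicon marks the carbon that becomes the nucleophilic end of 13 and is introduced by metalation between the carbamate and a methoxy group (via 4 and 5). Because 2 is symmetric, the two such positions are equivalent, so the first substitution raises no regiochemical question beyond avoiding the site between the two methoxy groups. Since 6 already carries the directing group that the next metalation needs, it is not isolated and both substituents are introduced in one flask. This demands that the silylation be complete and leave no chlorosilane behind.

**2 to 1.** The carbamate C–O bond is cut, giving the commercial phenol 1, which already holds the three oxygens of ring A in the correct 1,3,5 relationship.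

## Other disconnections considered

**Alternative 1:** Cut O1–C2. The forward key step is an intramolecular oxa-Michael addition of 2'-hydroxychalcone A1 under a chiral base or hydrogen-bond catalyst. This is the first route that comes to mind. Its bond-forming step is the microscopic reverse of the process that racemises flavanones, so enantiopurity depends on kinetic control in a reversible reaction. An unactivated chalcone also offers a bifunctional catalyst only one binding point, which usually forces an auxiliary ester to be installed and removed. The C8 regiochemistry would rest on ortho C-prenylation of a phenol. The chosen plan never forms the chalcone and buys the stereocenter.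

**Alternative 2:** Cut C2–C3. The forward key step is an enantioselective dirhodium-carbene insertion into the benzylic C–H bond of the O-benzyl ether in diazoketone A2, with a chiral catalyst such as Rh2(PTTL)4 of the handedness that delivers (2S)-15. The idea is attractive because the benzyl ether becomes C2 and ring B. Three things count against it. The carbene is flanked by two ortho alkoxy oxygens, each able to intercept it as a five-membered oxonium ylide (a 1,2-benzyl shift would then give a benzofuranone). Enantiocontrol rests entirely on the catalyst for an acceptor-only carbene closing a six-membered ring. The benzyl ether cannot be present during aryl metalation, so A2 needs roughly seven steps. The chosen plan is shorter and its stereocenter is secure from the start.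

**Alternative 3:** Cut C4a–C5 and C8–C8a, building ring A last on a preformed enantiopure ring C. The forward key step is a Diels–Alder reaction between bromo dihydropyranone A3 (from a catalytic asymmetric hetero-Diels–Alder reaction, then bromination) and the prenyl-bearing 1,3-dimethoxy-1-silyloxy diene A4. Loss of HBr and methanol, with desilylation on work-up, would aromatise the adduct to 5-hydroxyflavanone A5, followed by O-methylation. The polarity match is correct at every ring position. However, the enone double bond of A3 is a vinylogous ester whose LUMO is raised by O1, so it is a poor dienophile. Forcing or Lewis-acidic conditions threaten both the silyl ketene acetal and the O1–C2 bond. Methylating the hydrogen-bonded C5 hydroxyl of A5 needs base that opens ring C. The route is also longer, about eight steps in two branches.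

Key step: step 4

Assumption: ethyl (S)-3-hydroxy-3-phenylpropanoate (12) is taken as a commercial single enantiomer, and C2 of the target is S as read from the given SMILES.

## Route

Step 1
Reactants: 1 3,5-dimethoxyphenol
Product: 2 3,5-dimethoxyphenyl N-isopropylcarbamate
Conditions: i-PrNCO, Et3N (cat.), CH2Cl2, rt
Reagents that add atoms: isopropyl isocyanate, CC(C)N=C=O
Why: Base-catalysed addition of the phenol to the isocyanate (carbamoylation) installs a secondary O-aryl carbamate, which is the strongest ortho-directing group on the ring and a phenol mask that can later be removed without acid.

Step 2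
Reactants: 2 3,5-dimethoxyphenyl N-isopropylcarbamate, 3 1-bromo-3-methylbut-2-ene (prenyl bromide)
Product: 9 3,5-dimethoxy-2-(3-methylbut-2-en-1-yl)-6-(trimethylsilyl)phenyl N-isopropylcarbamate, via N-silyl carbamate 4 (not isolated), via first aryllithium 5 (not isolated), via N-silyl arylsilane 6 (not isolated), via second aryllithium 7 (not isolated), via N-silyl prenyl arene 8 (not isolated)
Conditions: TBSOTf (1.05 equiv), TMEDA, Et2O, 0 °C to rt; n-BuLi (2.0 equiv), −78 °C; TMSCl (1.0 equiv), −78 to 0 °C; s-BuLi (1.2 equiv), −78 °C; CuBr·SMe2 (10 mol%), 3 (1.5 equiv), −78 to −20 °C; aq. NH4Cl, rt
Reagents that add atoms: chlorotrimethylsilane, C[Si](C)(C)Cl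
Why: Two directed ortho-metalations on the in situ N-silylated secondary carbamate are run in one flask: the N-silyl carbamate and the adjacent methoxy group direct the first lithiation to the carbon between them (the two such sites of 2 are equivalent), and after silylation the only position still flanked by the carbamate and a methoxy group is the future C8, where the second lithiation and a copper-catalysed allylic substitution of 3 at its primary carbon should place the prenyl chain. Silicon is introduced before the prenyl group so that no acidic benzylic-allylic CH2 is present during a lithiation, one equivalent of TMSCl is used so that none is left to consume the second charge of base, the alkylation is run cold to forestall anionic ortho-Fries migration, and the neutral aqueous work-up hydrolyses the N–Si bond without protodesilylating the electron-rich arylsilane.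

Step 3
Reactants: 9 3,5-dimethoxy-2-(3-methylbut-2-en-1-yl)-6-(trimethylsilyl)phenyl N-isopropylcarbamate
Product: 11 3,5-dimethoxy-2-(3-methylbut-2-en-1-yl)-6-(trimethylsilyl)phenyl trifluoromethanesulfonate, via phenol 10 (not isolated)
Conditions: DBU (1.5 equiv), Et2NH (1.1 equiv), MeCN, 40 °C; then PhNTf2 (1.3 equiv), rt
Reagents that add atoms: N-phenylbis(trifluoromethanesulfonimide), O=S(=O)(N(c1ccccc1)S(=O)(=O)C(F)(F)F)C(F)(F)F
Why: E1cB cleavage of the secondary carbamate (DBU removes N–H, isopropyl isocyanate is expelled and scavenged by diethylamine) frees the phenoxide of 10 without acid, and sulfonylation in the same flask should give the ortho-silylaryl triflate, the standard fluoride-triggered aryne precursor. Telescoping avoids isolating the ortho-silyl phenol, which could lose silicon by carbon-to-oxygen migration.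

Step 4
Reactants: 11 3,5-dimethoxy-2-(3-methylbut-2-en-1-yl)-6-(trimethylsilyl)phenyl trifluoromethanesulfonate, 12 ethyl (S)-3-hydroxy-3-phenylpropanoate
Product: 15 candidone [(2S)-5,7-dimethoxy-8-(3-methylbut-2-en-1-yl)-2-phenyl-2,3-dihydro-4H-chromen-4-one], via aryne 13 (not isolated), via aryl anion 14 (not isolated)
Conditions: CsF (3 equiv), THF, rt to 40 °C; 11 added slowly to 12 (2 equiv)
Reagents that add atoms: none
Why: Proposed new method: fluoride removes the trimethylsilyl group of 11 and triflate departs to give aryne 13; the fluoride-activated hydroxyl (alkoxide) of 12 attacks C8a to give aryl anion 14 at C4a, which adds to the ester carbonyl through a six-membered transition state and expels ethoxide; the closest known reaction types are the fluoride-induced annulation of arynes with salicylate esters to xanthones and the insertion of arynes into the C–O bond of carboxylic acids, here extended to an aliphatic beta-hydroxy ester. Ring C is closed in two events, an intermolecular O1–C8a addition followed by a 6-exo-trig acyl substitution that forms C4–C4a. The only stereocenter, C2, is not created in this step: it is carried in from 12, none of its four bonds is broken, and S in 12 maps to 2S in 15 because the priority order O > phenyl > CH2 > H is unchanged. The step needs oxygen to add at C8a and not C4a; the C5 methoxy group, ortho to C4a, withdraws inductively and distorts the aryne so that C8a is the more electrophilic carbon and the developing negative charge at C4a is stabilised, which should outweigh the modest steric bias of the C8 prenyl group. It also needs acyl capture of 14 to outrun protonation, which the intramolecular six-membered attack, the aprotic medium and the slow generation of 13 should favour. The mild fluoride conditions are chosen to limit retro-aldol cleavage of the alkoxide of 12 and base-induced ring opening of 15; the prenyl alkene and the methyl ethers are inert to CsF.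

## Compound list

1 | 3,5-dimethoxyphenol | COc1cc(O)cc(OC)c1 | starting material
2 | 3,5-dimethoxyphenyl N-isopropylcarbamate | COc1cc(OC)cc(OC(=O)NC(C)C)c1 | intermediate
3 | 1-bromo-3-methylbut-2-ene (prenyl bromide) | BrCC=C(C)C | starting material
4 | 3,5-dimethoxyphenyl N-(tert-butyldimethylsilyl)-N-isopropylcarbamate | COc1cc(OC)cc(OC(=O)N(C(C)C)[Si](C)(C)C(C)(C)C)c1 | intermediate
5 | 2-lithio-3,5-dimethoxyphenyl N-(tert-butyldimethylsilyl)-N-isopropylcarbamate | [Li]c1c(OC)cc(OC)cc1OC(=O)N(C(C)C)[Si](C)(C)C(C)(C)C | intermediate
6 | 3,5-dimethoxy-2-(trimethylsilyl)phenyl N-(tert-butyldimethylsilyl)-N-isopropylcarbamate | C[Si](C)(C)c1c(OC)cc(OC)cc1OC(=O)N(C(C)C)[Si](C)(C)C(C)(C)C | intermediate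
7 | 2-lithio-3,5-dimethoxy-6-(trimethylsilyl)phenyl N-(tert-butyldimethylsilyl)-N-isopropylcarbamate | C[Si](C)(C)c1c(OC)cc(OC)c([Li])c1OC(=O)N(C(C)C)[Si](C)(C)C(C)(C)C | intermediate
8 | 3,5-dimethoxy-2-(3-methylbut-2-en-1-yl)-6-(trimethylsilyl)phenyl N-(tert-butyldimethylsilyl)-N-isopropylcarbamate | C[Si](C)(C)c1c(OC)cc(OC)c(CC=C(C)C)c1OC(=O)N(C(C)C)[Si](C)(C)C(C)(C)C | intermediate
9 | 3,5-dimethoxy-2-(3-methylbut-2-en-1-yl)-6-(trimethylsilyl)phenyl N-isopropylcarbamate | C[Si](C)(C)c1c(OC)cc(OC)c(CC=C(C)C)c1OC(=O)NC(C)C | intermediate
10 | 3,5-dimethoxy-2-(3-methylbut-2-en-1-yl)-6-(trimethylsilyl)phenol (present as its amidinium phenoxide) | C[Si](C)(C)c1c(OC)cc(OC)c(CC=C(C)C)c1O | intermediate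
11 | 3,5-dimethoxy-2-(3-methylbut-2-en-1-yl)-6-(trimethylsilyl)phenyl trifluoromethanesulfonate | C[Si](C)(C)c1c(OC)cc(OC)c(CC=C(C)C)c1OS(=O)(=O)C(F)(F)F | intermediate
12 | ethyl (S)-3-hydroxy-3-phenylpropanoate | CCOC(=O)C[C@H](O)c1ccccc1 | starting material
13 | 3,5-dimethoxy-6-(3-methylbut-2-en-1-yl)benzyne (1,2-didehydrobenzene; C1 = future C8a, C2 = future C4a) | COC1=CC(OC)=C(CC=C(C)C)C#C1 | intermediate
14 | ethyl (3S)-3-[2-cesio-3,5-dimethoxy-6-(3-methylbut-2-en-1-yl)phenoxy]-3-phenylpropanoate | CCOC(=O)C[C@H](Oc1c(CC=C(C)C)c(OC)cc(OC)c1[Cs])c1ccccc1 | intermediate
15 | candidone [(2S)-5,7-dimethoxy-8-(3-methylbut-2-en-1-yl)-2-phenyl-2,3-dihydro-4H-chromen-4-one] | COc1cc(OC)c2c(c1CC=C(C)C)O[C@H](c1ccccc1)CC2=O | target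

## Step count and least certain steps

Total step count: 4. Longest linear sequence: 4 steps (1 to 2 to 9 to 11 to 15); 3 and 12 are purchased.

**Key step (step 4), the step labelled as a proposed new method.** Four processes are most likely to go wrong.
- Proton transfer to the aryl anion 14 before it reaches the ester, which would stop at an uncyclised aryl ether.
- Retro-aldol fragmentation of the alkoxide of 12 before it is captured by 13, which costs material and configuration.
- Erosion of configuration at C2 of 15 by base-induced opening of the O1–C2 bond through the C3 enolate and reclosure, promoted by the ethoxide released.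
- Sluggish addition of a secondary aliphatic hydroxyl to the aryne under fluoride activation.

The fallback uses only known reaction types and sets out from 11. Heating 11 with acetic acid and CsF in THF generates 13, which inserts into the C–O bond of the acid (carboxylate adds at C8a, the acyl group migrates to C4a, the same polarisation as above) to give acetophenone F1. Condensation of F1 with N,N-dimethylformamide dimethyl acetal gives enaminone F2, and dilute acetic acid closes it to chromone F3. A rhodium-catalysed asymmetric 1,4-addition of phenylboronic acid to F3 ([RhOH(cod)]2 with an electron-poor chiral bisphosphine, ligand enantiomer chosen for 2S, toluene–water) then sets C2 under non-equilibrating conditions and returns to the route at 15.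

**Step 2.** Several processes threaten the one-flask sequence.
- The second lithiation has to proceed in the presence of the lithium salts of the first half; incomplete silylation or incomplete second metalation would leave monosubstituted material.
- The hindered aryllithium 7 may undergo carbamoyl migration (anionic ortho-Fries) as it warms before it is alkylated.
- Coupling with 3 may occur partly at the tertiary terminus, giving the 1,1-dimethylallyl isomer.
- Lithiation may occur partly at the position between the two methoxy groups.

The fallback separates the two metalations and builds the chain by allylation and olefin metathesis; it sets out from 2. The first half is run alone: 2 is N-silylated, lithiated and silylated as above (via 4, 5 and 6), and aqueous work-up at that point gives monosilyl carbamate F4, which can be purified. In a second flask F4 is N-silylated and lithiated afresh (passing again through 6 and 7), and the aryllithium is quenched at −78 °C with the more reactive and regiochemically unambiguous allyl bromide to give N-silyl allyl arene F5, which on work-up gives allyl carbamate F6. Cross-metathesis of F6 with 2-methylbut-2-ene using the second-generation Grubbs catalyst, RuCl2(=CHPh)(PCy3)(H2IMes), converts allyl into prenyl and returns to the route at 9.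

**Step 3.** Cleavage of the hindered, electron-rich aryl carbamate may be slow. While it proceeds, the ortho-silyl phenoxide may lose its aryl–silicon bond through attack of the phenoxide oxygen on silicon and protonation at carbon. Residual diethylamine may also consume part of the sulfonylating agent. The fallback dispenses with the carbamate: it creates the phenoxide at −78 °C by an oxygen-to-carbon silyl shift and traps it at once. It sets out from 1.
- O-Allylation (allyl bromide, K2CO3, acetone) gives allyl ether F7.
- Aromatic Claisen rearrangement (N,N-diethylaniline, 190 °C) gives 2-allylphenol F8.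
- Ortho-selective bromination (NBS, catalytic i-Pr2NH, CH2Cl2) gives bromophenol F9.
- O-Silylation with hexamethyldisilazane gives silyl ether F10.
- Bromine–lithium exchange with n-BuLi at −78 °C triggers the retro-Brook shift, and the resulting lithium phenoxide is trapped in the same flask with Tf2O to give allyl silyl triflate F11.
- Cross-metathesis of F11 with 2-methylbut-2-ene (second-generation Grubbs catalyst, RuCl2(=CHPh)(PCy3)(H2IMes)) returns to the route at 11.

## Further compounds

F1 | step 4 | 1-[2-hydroxy-4,6-dimethoxy-3-(3-methylbut-2-en-1-yl)phenyl]ethan-1-one | COc1cc(OC)c(C(C)=O)c(O)c1CC=C(C)C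
F2 | step 4 | (E)-3-(dimethylamino)-1-[2-hydroxy-4,6-dimethoxy-3-(3-methylbut-2-en-1-yl)phenyl]prop-2-en-1-one | COc1cc(OC)c(C(=O)/C=C/N(C)C)c(O)c1CC=C(C)C
F3 | step 4 | 5,7-dimethoxy-8-(3-methylbut-2-en-1-yl)-4H-chromen-4-one | COc1cc(OC)c2c(=O)ccoc2c1CC=C(C)C
F4 | step 2 | 3,5-dimethoxy-2-(trimethylsilyl)phenyl N-isopropylcarbamate | C[Si](C)(C)c1c(OC)cc(OC)cc1OC(=O)NC(C)C
F5 | step 2 | 2-allyl-3,5-dimethoxy-6-(trimethylsilyl)phenyl N-(tert-butyldimethylsilyl)-N-isopropylcarbamate | C[Si](C)(C)c1c(OC)cc(OC)c(CC=C)c1OC(=O)N(C(C)C)[Si](C)(C)C(C)(C)C
F6 | step 2 | 2-allyl-3,5-dimethoxy-6-(trimethylsilyl)phenyl N-isopropylcarbamate | C[Si](C)(C)c1c(OC)cc(OC)c(CC=C)c1OC(=O)NC(C)C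
F7 | step 3 | 1-(allyloxy)-3,5-dimethoxybenzene | C=CCOc1cc(OC)cc(OC)c1
F8 | step 3 | 2-allyl-3,5-dimethoxyphenol | C=CCc1c(O)cc(OC)cc1OC
F9 | step 3 | 2-allyl-6-bromo-3,5-dimethoxyphenol | C=CCc1c(O)c(Br)c(OC)cc1OC
F10 | step 3 | (2-allyl-6-bromo-3,5-dimethoxyphenoxy)trimethylsilane | C=CCc1c(O[Si](C)(C)C)c(Br)c(OC)cc1OC
F11 | step 3 | 2-allyl-3,5-dimethoxy-6-(trimethylsilyl)phenyl trifluoromethanesulfonate | C=CCc1c(OS(=O)(=O)C(F)(F)F)c([Si](C)(C)C)c(OC)cc1OC
A1 | alternative 1 | (E)-1-[2-hydroxy-4,6-dimethoxy-3-(3-methylbut-2-en-1-yl)phenyl]-3-phenylprop-2-en-1-one | COc1cc(OC)c(C(=O)/C=C/c2ccccc2)c(O)c1CC=C(C)C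
A2 | alternative 2 | 1-[2-(benzyloxy)-4,6-dimethoxy-3-(3-methylbut-2-en-1-yl)phenyl]-2-diazoethan-1-one | COc1cc(OC)c(C(=O)C=[N+]=[N-])c(OCc2ccccc2)c1CC=C(C)C
A3 | alternative 3 | (2S)-5-bromo-2-phenyl-2,3-dihydro-4H-pyran-4-one | BrC1=CO[C@H](c2ccccc2)CC1=O
A4 | alternative 3 | [(1,3-dimethoxy-7-methylocta-1,3,6-trien-1-yl)oxy]trimethylsilane | COC(O[Si](C)(C)C)=CC(OC)=CCC=C(C)C
A5 | alternative 3 | (2S)-5-hydroxy-7-methoxy-8-(3-methylbut-2-en-1-yl)-2-phenyl-2,3-dihydro-4H-chromen-4-one | COc1cc(O)c2c(c1CC=C(C)C)O[C@H](c1ccccc1)CC2=O
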